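**Retrosynthetic overview**
1. Ester bond last: the only secondary hydroxyl of the sesquiterpene triol is acylated with O-silyl vanillic acid (built on catechol by O-methylation, para-bromination, silylation, Li/CO2), then desilylated.
2. Tertiary allylic carbinol from MeMgBr/CeCl3 on a cyclohept-2-enone; the neighbouring secondary hydroxyl from copper-catalysed β-borylation/oxidation of a cross-conjugated cycloheptadienone.
3. Five-membered ring (formed last): intramolecular vinylogous aldol of the dienone γ-carbon onto a side-chain isopropyl ketone, which sets the ring fusion and the isopropyl carbinol.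
4. Seven-membered ring (made from the purchased six-membered ring): Saegusa–Ito one-carbon ring expansion of a siloxycyclopropane (key step), then α′-dehydrogenation.
5. Quaternary stereocentre (first stereocentre): copper-catalysed asymmetric conjugate addition of a ketal-protected Grignard reagent to 3-methylcyclohex-2-en-1-one.

Assumption: 4-methylpent-1-en-3-one is taken as purchasable; locants in the Why lines are those of the compound names.

**Step 1**
Reactants: 1 4-methylpent-1-en-3-one
Product: 3 2-(2-bromoethyl)-2-(propan-2-yl)-1,3-dioxolane, via bromo ketone 2 (not isolated)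
Conditions: HBr (g), CH2Cl2, 0 °C; then HOCH2CH2OH, p-TsOH (cat.), 23 °C
Reagents that add atoms: hydrogen bromide, Br; ethane-1,2-diol, OCCO
Why: Conjugate (Michael) addition of HBr to the enone followed by acid-catalysed ketalisation gives the masked β-bromo ketone needed for Grignard formation, and no stereocentre is formed.

**Step 2**
Reactants: 3 2-(2-bromoethyl)-2-(propan-2-yl)-1,3-dioxolane; 4 3-methylcyclohex-2-en-1-one
Product: 7 trimethyl{[(3R)-3-methyl-3-{2-[2-(propan-2-yl)-1,3-dioxolan-2-yl]ethyl}cyclohex-1-en-1-yl]oxy}silane, via Grignard reagent 5 (not isolated), via magnesium enolate 6 (not isolated)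
Conditions: Mg, THF, 35 °C; then Cu(OTf)2 (3 mol %), chiral imidazolinium chloride (NHC precursor, 4 mol %), 4, Et2O, −30 °C; then TMSCl, Et3N, HMPA, −30 → 0 °C
Reagents that add atoms: chlorotrimethylsilane, C[Si](C)(C)Cl
Why: Copper-catalysed asymmetric conjugate addition of a Grignard reagent to a β-substituted cyclohexenone, in which the catalyst formed from Cu(OTf)2 and the chiral NHC ligand selects the enone face and sets the quaternary centre as R, and the regiodefined magnesium enolate is silylated on oxygen.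

**Step 3**
Reactants: 7 trimethyl{[(3R)-3-methyl-3-{2-[2-(propan-2-yl)-1,3-dioxolan-2-yl]ethyl}cyclohex-1-en-1-yl]oxy}silane
Product: 8 trimethyl{[(5R)-5-methyl-5-{2-[2-(propan-2-yl)-1,3-dioxolan-2-yl]ethyl}bicyclo[4.1.0]heptan-1-yl]oxy}silane (both cyclopropane-fusion isomers)
Conditions: Et2Zn, CH2I2, toluene, 0 → 23 °C
Reagents that add atoms: diiodomethane, ICI
Why: Simmons–Smith (Furukawa) cyclopropanation of the electron-rich silyl enol ether by EtZnCH2I; the two new cyclopropane stereocentres are destroyed in step 4, so their configuration does not matter.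

**Step 4**
Reactants: 8 trimethyl{[(5R)-5-methyl-5-{2-[2-(propan-2-yl)-1,3-dioxolan-2-yl]ethyl}bicyclo[4.1.0]heptan-1-yl]oxy}silane
Product: 10 (4R)-4-methyl-4-{2-[2-(propan-2-yl)-1,3-dioxolan-2-yl]ethyl}cyclohept-2-en-1-one, via chloro ketone 9 (not isolated)
Conditions: FeCl3, pyridine, DMF, 0 → 23 °C; then NaOAc, MeOH, 65 °C
Reagents that add atoms: none
Why: Saegusa–Ito ring expansion, in which one-electron oxidation of the siloxycyclopropane by FeCl3 gives an alkoxy radical, β-scission of the internal cyclopropane bond enlarges the ring to a β-keto radical, chlorine transfer gives 9 and E1cB loss of HCl gives the cycloheptenone with the quaternary centre untouched.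

**Step 5**
Reactants: 10 (4R)-4-methyl-4-{2-[2-(propan-2-yl)-1,3-dioxolan-2-yl]ethyl}cyclohept-2-en-1-one
Product: 12 (4S)-4-methyl-4-{2-[2-(propan-2-yl)-1,3-dioxolan-2-yl]ethyl}cyclohepta-2,6-dien-1-one, via lithium dienolate 11 (not isolated)
Conditions: LiN(i-Pr)2, THF, −78 °C; then PhS(Cl)=N-t-Bu, −78 °C
Reagents that add atoms: none
Why: Mukaiyama dehydrogenation, in which the only enolisable position of 10 (C-7) gives the cross-conjugated lithium enolate, this is sulfenylated by the sulfinimidoyl chloride and the adduct eliminates the sulfenamide in situ to give the second enone (the descriptor changes from R to S by CIP ranking only).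

**Step 6**
Reactants: 12 (4S)-4-methyl-4-{2-[2-(propan-2-yl)-1,3-dioxolan-2-yl]ethyl}cyclohepta-2,6-dien-1-one
Product: 14 (3R,3aR,8aR)-3-hydroxy-8a-methyl-3-(propan-2-yl)-2,3,3a,8a-tetrahydroazulen-6(1H)-one, via diketone 13 (not isolated)
Conditions: 1 M HCl, THF, 40 °C; then aq. KOH to pH 13, MeOH, 0 → 23 °C
Reagents that add atoms: water, O
Why: Proposed new method: after acid unmasking of the ketone, hydroxide reversibly deprotonates the γ-CH2 (C-5 of 13), the only acidic site of the cross-conjugated dienone and several pKa units more acidic than the α-CH of the saturated side-chain ketone, the delocalised trienolate can reach the isopropyl ketone in a five-membered transition state only through its γ-carbon (attack through the α-carbon would give a bridged seven-membered ring), and because this vinylogous aldol addition is reversible the product is expected to settle on the trans-fused diastereomer in which the bulky isopropyl group is anti to C-4 and on the face of H-3a, so that the existing 8a centre fixes both new stereocentres (3R,3aR); the closest known reaction types are intermolecular vinylogous aldol additions of dienolates and base-mediated intramolecular aldol cyclisations of diketones, neither of which has been shown for a cross-conjugated cycloheptadienone donor closing onto a ketone to set a ring fusion.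

**Step 7**
Reactants: 14 (3R,3aR,8aR)-3-hydroxy-8a-methyl-3-(propan-2-yl)-2,3,3a,8a-tetrahydroazulen-6(1H)-one
Product: 16 (3R,3aS,4S,8aR)-3,4-dihydroxy-8a-methyl-3-(propan-2-yl)-2,3,3a,4,5,8a-hexahydroazulen-6(1H)-one, via boronate 15 (not isolated)
Conditions: CuCl (5 mol %), Josiphos (6 mol %, as the matched enantiomer), NaOt-Bu (10 mol %), B2pin2, MeOH, THF, 0 °C; then H2O2, NaHCO3, THF/H2O, 0 °C
Reagents that add atoms: hydrogen peroxide, OO
Why: Copper-catalysed conjugate borylation, in which the Cu–Bpin species formed from CuCl and B2pin2 adds to C-4 of the less hindered enone arm (C-8 of the other arm is shielded by the quaternary C-8a) on the face of H-3a away from the pseudo-axial 8a-methyl group, a preference reinforced by the chiral bisphosphine, and stereoretentive oxidation of the C–B bond gives the 4S alcohol (the 3a descriptor changes from R to S by CIP ranking only).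

**Step 8**
Reactants: 16 (3R,3aS,4S,8aR)-3,4-dihydroxy-8a-methyl-3-(propan-2-yl)-2,3,3a,4,5,8a-hexahydroazulen-6(1H)-one
Product: 17 (3R,3aS,4S,6S,8aR)-6,8a-dimethyl-3-(propan-2-yl)-1,2,3,3a,4,5,6,8a-octahydroazulene-3,4,6-triol
Conditions: MeMgBr, CeCl3, THF, −78 °C
Reagents that add atoms: methylmagnesium bromide, C[Mg]Br
Why: Imamoto-type 1,2-addition of the reagent made from MeMgBr and CeCl3 to the enone carbonyl suppresses enolisation and retro-aldol of the β-hydroxy ketone, and methyl attacks the carbonyl face opposite the pseudo-axial 8a-methyl group, which sits across the ring alkene directly under C-6, so the new hydroxyl ends up cis to that methyl and trans to the 4-hydroxyl (6S).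

**Step 9**
Reactants: 18 benzene-1,2-diol
Product: 19 2-methoxyphenol
Conditions: MeI (1.0 equiv), K2CO3, acetone, 56 °C
Reagents that add atoms: iodomethane, CI
Why: Williamson ether synthesis with one equivalent of MeI methylates one of the two equivalent phenoxide oxygens.

**Step 10**
Reactants: 19 2-methoxyphenol
Product: 20 4-bromo-2-methoxyphenol
Conditions: NBS, MeCN, 0 °C
Reagents that add atoms: N-bromosuccinimide, O=C1CCC(=O)N1Br
Why: Electrophilic aromatic bromination occurs para to the free hydroxyl, the strongest directing group on the ring.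

**Step 11**
Reactants: 20 4-bromo-2-methoxyphenol
Product: 21 (4-bromo-2-methoxyphenoxy)(tert-butyl)dimethylsilane
Conditions: TBSCl, imidazole, DMF, 23 °C
Reagents that add atoms: tert-butyl(chloro)dimethylsilane, CC(C)(C)[Si](C)(C)Cl
Why: Imidazole-promoted O-silylation protects the phenol for the lithiation and the esterification.

**Step 12**
Reactants: 21 (4-bromo-2-methoxyphenoxy)(tert-butyl)dimethylsilane
Product: 23 4-{[tert-butyl(dimethyl)silyl]oxy}-3-methoxybenzoic acid, via aryllithium 22 (not isolated)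
Conditions: n-BuLi, THF, −78 °C; then CO2; then 1 M HCl to pH 3
Reagents that add atoms: carbon dioxide, O=C=O
Why: Bromine–lithium exchange followed by carboxylation of the aryllithium places the carboxyl group para to the silyloxy group.

**Step 13**
Reactants: 23 4-{[tert-butyl(dimethyl)silyl]oxy}-3-methoxybenzoic acid; 17 (3R,3aS,4S,6S,8aR)-6,8a-dimethyl-3-(propan-2-yl)-1,2,3,3a,4,5,6,8a-octahydroazulene-3,4,6-triol
Product: 25 (3R,3aS,4S,6S,8aR)-3,6-dihydroxy-6,8a-dimethyl-3-(propan-2-yl)-1,2,3,3a,4,5,6,8a-octahydroazulen-4-yl 4-{[tert-butyl(dimethyl)silyl]oxy}-3-methoxybenzoate, via mixed anhydride 24 (not isolated)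
Conditions: 2,4,6-Cl3C6H2COCl, Et3N, THF, 23 °C; then 17, DMAP, toluene, 40 °C
Reagents that add atoms: none
Why: Yamaguchi esterification through the mixed anhydride, in which DMAP-mediated acyl transfer occurs only at the secondary 4-hydroxyl because the two tertiary hydroxyls are too hindered, and the carbinol configuration is retained because the C–O bond of the alcohol is not broken.

**Step 14**
Reactants: 25 (3R,3aS,4S,6S,8aR)-3,6-dihydroxy-6,8a-dimethyl-3-(propan-2-yl)-1,2,3,3a,4,5,6,8a-octahydroazulen-4-yl 4-{[tert-butyl(dimethyl)silyl]oxy}-3-methoxybenzoate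
Product: 26 (3R,3aS,4S,6S,8aR)-3,6-dihydroxy-6,8a-dimethyl-3-(propan-2-yl)-1,2,3,3a,4,5,6,8a-octahydroazulen-4-yl 4-hydroxy-3-methoxybenzoate
Conditions: Bu4NF, AcOH, THF, 0 °C
Reagents that add atoms: none
Why: Fluoride-induced cleavage of the aryl silyl ether, buffered with AcOH so that the ester and the tertiary allylic alcohol survive, releases the phenol and touches no stereocentre.

**Compound list**
1 | 4-methylpent-1-en-3-one | C=CC(=O)C(C)C | starting material
2 | 1-bromo-4-methylpentan-3-one | BrCCC(=O)C(C)C | intermediate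
3 | 2-(2-bromoethyl)-2-(propan-2-yl)-1,3-dioxolane | BrCCC1(OCCO1)C(C)C | intermediate
4 | 3-methylcyclohex-2-en-1-one | CC1=CC(=O)CCC1 | starting material
5 | bromo{2-[2-(propan-2-yl)-1,3-dioxolan-2-yl]ethyl}magnesium | Br[Mg]CCC1(OCCO1)C(C)C | intermediate
6 | bromomagnesium (3R)-3-methyl-3-{2-[2-(propan-2-yl)-1,3-dioxolan-2-yl]ethyl}cyclohex-1-en-1-olate | Br[Mg]OC1=C[C@@](C)(CCC2(OCCO2)C(C)C)CCC1 | intermediate
7 | trimethyl{[(3R)-3-methyl-3-{2-[2-(propan-2-yl)-1,3-dioxolan-2-yl]ethyl}cyclohex-1-en-1-yl]oxy}silane | C[Si](C)(C)OC1=C[C@@](C)(CCC2(OCCO2)C(C)C)CCC1 | intermediate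
8 | trimethyl{[(5R)-5-methyl-5-{2-[2-(propan-2-yl)-1,3-dioxolan-2-yl]ethyl}bicyclo[4.1.0]heptan-1-yl]oxy}silane, both cyclopropane-fusion isomers | C[Si](C)(C)OC12CCC[C@](C)(CCC3(OCCO3)C(C)C)C1C2 | intermediate
9 | (4R)-3-chloro-4-methyl-4-{2-[2-(propan-2-yl)-1,3-dioxolan-2-yl]ethyl}cycloheptan-1-one, both C-3 epimers | O=C1CC(Cl)[C@@](C)(CCC2(OCCO2)C(C)C)CCC1 | intermediate
10 | (4R)-4-methyl-4-{2-[2-(propan-2-yl)-1,3-dioxolan-2-yl]ethyl}cyclohept-2-en-1-one | O=C1C=C[C@@](C)(CCC2(OCCO2)C(C)C)CCC1 | intermediate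
11 | lithium (5R)-5-methyl-5-{2-[2-(propan-2-yl)-1,3-dioxolan-2-yl]ethyl}cyclohepta-1,6-dien-1-olate | [Li]OC1=CCC[C@](C)(CCC2(OCCO2)C(C)C)C=C1 | intermediate
12 | (4S)-4-methyl-4-{2-[2-(propan-2-yl)-1,3-dioxolan-2-yl]ethyl}cyclohepta-2,6-dien-1-one | O=C1C=C[C@@](C)(CCC2(OCCO2)C(C)C)CC=C1 | intermediate
13 | (4S)-4-methyl-4-(4-methyl-3-oxopentyl)cyclohepta-2,6-dien-1-one | O=C1C=C[C@@](C)(CCC(=O)C(C)C)CC=C1 | intermediate
14 | (3R,3aR,8aR)-3-hydroxy-8a-methyl-3-(propan-2-yl)-2,3,3a,8a-tetrahydroazulen-6(1H)-one (trans ring fusion; 3-OH cis to the 8a-methyl) | C1=CC(=O)C=C[C@@]2(C)CC[C@@](O)(C(C)C)[C@H]12 | intermediate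
15 | (3R,3aR,4S,8aR)-3-hydroxy-8a-methyl-3-(propan-2-yl)-4-(4,4,5,5-tetramethyl-1,3,2-dioxaborolan-2-yl)-2,3,3a,4,5,8a-hexahydroazulen-6(1H)-one (boron cis to H-3a) | CC1(C)OB(OC1(C)C)[C@H]2CC(=O)C=C[C@@]3(C)CC[C@@](O)(C(C)C)[C@H]23 | intermediate
16 | (3R,3aS,4S,8aR)-3,4-dihydroxy-8a-methyl-3-(propan-2-yl)-2,3,3a,4,5,8a-hexahydroazulen-6(1H)-one | O[C@H]1CC(=O)C=C[C@@]2(C)CC[C@@](O)(C(C)C)[C@H]12 | intermediate
17 | (3R,3aS,4S,6S,8aR)-6,8a-dimethyl-3-(propan-2-yl)-1,2,3,3a,4,5,6,8a-octahydroazulene-3,4,6-triol | O[C@H]1C[C@](C)(O)C=C[C@@]2(C)CC[C@@](O)(C(C)C)[C@H]12 | intermediate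
18 | benzene-1,2-diol (catechol) | Oc1ccccc1O | starting material
19 | 2-methoxyphenol | COc1ccccc1O | intermediate
20 | 4-bromo-2-methoxyphenol | COc1cc(Br)ccc1O | intermediate
21 | (4-bromo-2-methoxyphenoxy)(tert-butyl)dimethylsilane | COc1cc(Br)ccc1O[Si](C)(C)C(C)(C)C | intermediate
22 | (4-{[tert-butyl(dimethyl)silyl]oxy}-3-methoxyphenyl)lithium | [Li]c1ccc(O[Si](C)(C)C(C)(C)C)c(OC)c1 | intermediate
23 | 4-{[tert-butyl(dimethyl)silyl]oxy}-3-methoxybenzoic acid | COc1cc(C(=O)O)ccc1O[Si](C)(C)C(C)(C)C | intermediate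
24 | 4-{[tert-butyl(dimethyl)silyl]oxy}-3-methoxybenzoic 2,4,6-trichlorobenzoic anhydride | COc1cc(C(=O)OC(=O)c2c(Cl)cc(Cl)cc2Cl)ccc1O[Si](C)(C)C(C)(C)C | intermediate
25 | (3R,3aS,4S,6S,8aR)-3,6-dihydroxy-6,8a-dimethyl-3-(propan-2-yl)-1,2,3,3a,4,5,6,8a-octahydroazulen-4-yl 4-{[tert-butyl(dimethyl)silyl]oxy}-3-methoxybenzoate | COc1cc(C(=O)O[C@H]2C[C@](C)(O)C=C[C@@]3(C)CC[C@@](O)(C(C)C)[C@H]23)ccc1O[Si](C)(C)C(C)(C)C | intermediate
26 | (3R,3aS,4S,6S,8aR)-3,6-dihydroxy-6,8a-dimethyl-3-(propan-2-yl)-1,2,3,3a,4,5,6,8a-octahydroazulen-4-yl 4-hydroxy-3-methoxybenzoate | COc1cc(C(=O)O[C@H]2C[C@](C)(O)C=C[C@@]3(C)CC[C@@](O)(C(C)C)[C@H]23)ccc1O | target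

**Step count and risks**
Total step count: 14. Longest linear sequence: 10 (steps 1–8, 13, 14).

Most likely to fail, first: step 6, the new vinylogous aldol. The trans ring fusion and the 3R carbinol rest on thermodynamic control that is argued, not demonstrated. Michael closure of the side-chain enolate onto the enone or dehydration of the product could also compete. The fallback uses known reactions and makes the trienolate reductively, without base. It sets out from 12: Wohl–Ziegler bromination (NBS, (PhCO2)2, PhCF3, 80 °C) of the γ-CH2 gives 5-bromo-4-methyl-4-{2-[2-(propan-2-yl)-1,3-dioxolan-2-yl]ethyl}cyclohepta-2,6-dien-1-one F1. Aqueous HCl in THF unmasks the ketone to give 5-bromo-4-methyl-4-(4-methyl-3-oxopentyl)cyclohepta-2,6-dien-1-one F2. SmI2 (THF, −78 °C) then reduces the allylic bromide to the samarium trienolate, which closes onto the isopropyl ketone in a vinylogous Reformatsky reaction. The fallback comes back to the route at 14 after separation of diastereomers.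

Second: step 7, site and face selectivity of the conjugate borylation. The fallback delivers the oxygen as a nucleophilic oxidant and sets out from 14. Weitz–Scheffer epoxidation (t-BuOOH, DBU, CH2Cl2) of the less hindered enone arm gives (3R,3aS,8aR)-4,5-epoxy-3-hydroxy-8a-methyl-3-(propan-2-yl)-2,3,3a,4,5,8a-hexahydroazulen-6(1H)-one, epoxide oxygen cis to H-3a, F3. Reductive cleavage of the Cα–O bond with Na[PhSeB(OEt)3] (EtOH, AcOH) brings it back to the route at 16.

Third: step 8, face selectivity of the methyl addition.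

**Further compounds**
F1 | step 6 | 5-bromo-4-methyl-4-{2-[2-(propan-2-yl)-1,3-dioxolan-2-yl]ethyl}cyclohepta-2,6-dien-1-one, quaternary carbon as in 12, both bromide epimers | O=C1C=C[C@@](C)(CCC2(OCCO2)C(C)C)C(Br)C=C1
F2 | step 6 | 5-bromo-4-methyl-4-(4-methyl-3-oxopentyl)cyclohepta-2,6-dien-1-one, quaternary carbon as in 12, both bromide epimers | O=C1C=C[C@@](C)(CCC(=O)C(C)C)C(Br)C=C1
F3 | step 7 | (3R,3aS,8aR)-4,5-epoxy-3-hydroxy-8a-methyl-3-(propan-2-yl)-2,3,3a,4,5,8a-hexahydroazulen-6(1H)-one, epoxide oxygen cis to H-3a | O1[C@H]2[C@@H]1C(=O)C=C[C@@]3(C)CC[C@@](O)(C(C)C)[C@H]23
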